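The runs are simulated on assumed constants; scatter was added.

Substrate that disappears turns up as target: east reads 101% at 6.00 h, with a scatter of 1.5 percentage points. So you reckon just the small remainder of substrate and subtract it from the charge.

the same everywhere: substrate 0.30 M; free catalyst 0.5 mol%
- east: added ligand 0.72 mM; run made earlier
- north-west: added ligand 6.9 mM; run made earlier
- Sunday's: added ligand 1.0 mM; time 8.0 h
- Wednesday's: added ligand 2.0 mM; time 8.0 h
- Tuesday's: added ligand 4.0 mM; time 8.0 h
- Saturday's: added ligand 8.0 mM; time 8.0 h

The earlier runs share 0.30 M substrate and 0.5 mol% free catalyst, so follow the added ligand.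

- east (time / h: target / %): 1.00: 68; 2.50: 95; 3.00: 98; 5.00: 99; 6.00: 101
- north-west (time / h: target / %): 1.00: 37; 2.50: 69; 3.00: 72; 5.00: 90; 6.00: 92

(each reading ± 1.5 percentage points)

- the numbers in the tables scatter with a standard deviation of 1.5 percentage points
- "hardly changes" means that all values lie within two and a half points (for a concentration: within two and a half percent of the largest)

Take the lifetime, the time in which the remaining substrate falls by a factor e (a pseudo-first-order reading). East's first reading gives 0.878 h and north-west's gives 2.16 h. North-west's lifetime puts its target at 90.1% by 5.00 h, and the reading there is 90%, so the reading holds up.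

Between the two runs, 4.22 mM of added ligand adds one east lifetime, and that amount is the drag. Two runs draw a straight line and no more, and Saturday's 8.0 mM lies just past north-west's 6.9 mM, so this is a bet.

* amount of target at the end, in percent of the substrate charged for Sunday's, Wednesday's, Tuesday's, Saturday's, in this order
* the course of these numbers from the first flask to the last (falls, then rises / rises, then falls / falls all the way / rises all the way / hardly changes)

My reckoning: Saturday's lifetime is 2.39 h, leaving 3.53% of the substrate after 8.0 h. Tuesday's is 1.56 h, leaving 0.594%. Sunday's leaves 0.0194%. The row therefore falls all the way, spanning 3.5 points, outside what "hardly changes" allows.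

The forecast gives 100%, 99.9%, 99.4% and 96%, course falls all the way, on the ground that “Added ligand therefore slows the reaction, presumably by tying up catalyst.” Its last figure lies 0.47 points under mine.

The flasks give 100%, 99.9%, 99.6% and 96.7%, course falls all the way.

    substrate + free catalyst ⇌ catalyst intermediate (K = 0.900 /M, k = 0.370 /M/s)
    free catalyst + added ligand ⇌ idle complex, settled at all times (K = 330 /M)
    catalyst intermediate → free catalyst + target (k = 1.00 /s)

Set 8.0 h against the lifetime: Saturday's 2.39 h, built from the drag of 4.22 mM, gives 3.35 lifetimes and a reckoned remainder of 3.53%, and the flask holds 3.3% of its substrate, with 69.6% of its catalyst as idle complex at 8.00 h. Tuesday's lifetime of 1.56 h, from the same drag, gives 5.13 lifetimes and a reckoned 0.594%, and that flask holds 0.43% of its substrate.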